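The cyclopentene is disconnected at its two saturated ring bonds, C4–C5 and C2–C3 (ring numbering: C1 bears CH2OAc, C2 the formyl group, C3 the side chain). One flask closes both: the γ-carbon of the methyl acetoacetate dianion displaces an allylic bromide (C4–C5), the unmasked α-branched enal then accepts the β-keto ester in an amine-catalysed 5-exo Michael addition (C2–C3) that sets C3 and the side-chain α-carbon. The step exploits that ring C3 is β to the side-chain formyl carbon and that C5 is γ to the C2 carboxyl carbon once C1 is a ketone. The precursor is an acyclic bromo enal acetal built from geranyl bromide; C1 is elaborated afterwards.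

Key step: step 4

Remark: the E/Z mixture at the trisubstituted alkene of bromide 6 is assumed to converge on the (E)-enal 9 under the acidic, amine-containing conditions of step 4 (reversible dienol/dienamine formation).

Step 1
Reactants: 1 geranyl bromide; 2 1,1-dimethoxypropan-2-one
Product: 3 (5E)-1,1-dimethoxy-6,10-dimethylundeca-5,9-dien-2-one
Conditions: 2, LDA, THF, −78 °C; then 1, DMPU, −78 °C to 0 °C
Reagents that add atoms: none
Why: Kinetic deprotonation at the methyl group and SN2 alkylation of the lithium enolate by the allylic bromide (ketone enolate alkylation) should give 3 with the E-alkene untouched; no stereocentre is formed.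

Step 2
Reactants: 3 (5E)-1,1-dimethoxy-6,10-dimethylundeca-5,9-dien-2-one; 4 vinylmagnesium bromide
Product: 5 (6E)-3-(dimethoxymethyl)-7,11-dimethyldodeca-1,6,10-trien-3-ol (racemic)
Conditions: THF, −78 °C to 0 °C; then H2O
Reagents that add atoms: none
Why: 1,2-Addition of the vinyl Grignard reagent to the ketone (Grignard addition) should give the tertiary vinyl carbinol; its stereocentre is racemic and is destroyed in step 3.

Step 3
Reactants: 5 (6E)-3-(dimethoxymethyl)-7,11-dimethyldodeca-1,6,10-trien-3-ol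
Product: 6 (6E)-1-bromo-3-(dimethoxymethyl)-7,11-dimethyldodeca-2,6,10-triene (2E/2Z mixture)
Conditions: PBr3 (0.4 equiv), pyridine (cat.), Et2O, −20 °C to 0 °C
Reagents that add atoms: phosphorus tribromide, BrP(Br)Br
Why: SN2′ bromination of a tertiary vinyl carbinol (allylic transposition, as used for tertiary terpene alcohols) should give the primary allylic bromide; the electron-withdrawing acetal disfavours a free cation and hence cation–olefin cyclisation.

Step 4
Reactants: 6 (6E)-1-bromo-3-(dimethoxymethyl)-7,11-dimethyldodeca-2,6,10-triene; 7 methyl acetoacetate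
Product: 10 methyl (5R)-5-[(2S,5E)-6,10-dimethyl-1-oxoundeca-5,9-dien-2-yl]-2-oxocyclopentane-1-carboxylate, via keto ester acetal 8 (not isolated), via keto ester enal 9 (not isolated)
Conditions: 7, NaH, then n-BuLi, THF, 0 °C; 6, 0 °C to rt; then CF3CO2H, H2O, rt; then 9-amino-9-deoxy-epi-quinine or 9-amino-9-deoxy-epi-quinidine (20 mol %; the pseudo-enantiomer that gives the (5R) ring carbon of 10), rt
Reagents that add atoms: water, O
Why: The acetoacetate dianion reacts only at its γ-carbon with the primary allylic bromide (SN2), forming the C4–C5 ring bond; aqueous acid then unmasks the enal, and the primary amine converts it into an (E)-iminium ion whose β-carbon is attacked by the tethered β-keto ester enol, forming the C2–C3 ring bond. The closest known reaction types are the γ-alkylation of β-keto ester dianions and the iminium-catalysed Michael addition of 1,3-dicarbonyl compounds to α-branched enals with cinchona-derived primary amines. The ring closes in a 5-exo-trig mode with respect to the acceptor (5-enolendo for the nucleophile, as in the aldol closure of 1,4-diketones), which is acceptable because the addition is reversible and the β-keto ester is the thermodynamic sink. The ring stereocentre is controlled by the catalyst, chosen so that the enol adds to the Re face of the iminium β-carbon. The side-chain α-stereocentre is set by protonation of the resulting enamine on its Re face, anti to the new ring bond in the conformer that minimises allylic strain, reinforced by the catalyst. The step needs γ- over α-alkylation (secured by the dianion), cyclisation over intermolecular condensation (five-atom tether) and a catalysed pathway faster than the acid-mediated racemic closure (mild acid, prompt addition of the amine).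

Step 5
Reactants: 10 methyl (5R)-5-[(2S,5E)-6,10-dimethyl-1-oxoundeca-5,9-dien-2-yl]-2-oxocyclopentane-1-carboxylate
Product: 11 methyl (5R)-5-[(2S,5E)-6,10-dimethyl-1-oxoundeca-5,9-dien-2-yl]-2-{[(trifluoromethyl)sulfonyl]oxy}cyclopent-1-ene-1-carboxylate
Conditions: Tf2O, i-Pr2NEt, CH2Cl2, −78 °C
Reagents that add atoms: trifluoromethanesulfonic anhydride, O=S(=O)(OS(=O)(=O)C(F)(F)F)C(F)(F)F
Why: O-Sulfonylation of the β-keto ester enol (vinyl triflate formation) is far faster than enolisation of the aldehyde with a hindered amine at −78 °C, so the side-chain α-centre should survive.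

Step 6
Reactants: 11 methyl (5R)-5-[(2S,5E)-6,10-dimethyl-1-oxoundeca-5,9-dien-2-yl]-2-{[(trifluoromethyl)sulfonyl]oxy}cyclopent-1-ene-1-carboxylate
Product: 12 (3R)-2-(hydroxymethyl)-3-[(2S,5E)-1-hydroxy-6,10-dimethylundeca-5,9-dien-2-yl]cyclopent-1-en-1-yl trifluoromethanesulfonate
Conditions: i-Bu2AlH (4 equiv), CH2Cl2, −78 °C; then aq. potassium sodium tartrate
Reagents that add atoms: none
Why: Hydride reduction with i-Bu2AlH converts the conjugated ester into the allylic alcohol and the aldehyde into the primary alcohol while the vinyl triflate is inert at −78 °C; the epimerisable centre is thereby locked until the last step.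

Step 7
Reactants: 13 (tributylstannyl)methanol
Product: 14 (tributylstannyl)methyl acetate
Conditions: Ac2O, pyridine, DMAP (cat.), CH2Cl2, 0 °C to rt
Reagents that add atoms: acetic anhydride, CC(=O)OC(C)=O
Why: DMAP-catalysed acetylation of the primary alcohol gives the acetoxymethyl stannane needed for step 8.

Step 8
Reactants: 12 (3R)-2-(hydroxymethyl)-3-[(2S,5E)-1-hydroxy-6,10-dimethylundeca-5,9-dien-2-yl]cyclopent-1-en-1-yl trifluoromethanesulfonate; 14 (tributylstannyl)methyl acetate
Product: 15 [(3R)-2-(hydroxymethyl)-3-[(2S,5E)-1-hydroxy-6,10-dimethylundeca-5,9-dien-2-yl]cyclopent-1-en-1-yl]methyl acetate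
Conditions: Pd(PPh3)4 (10 mol %), LiCl (3 equiv), 1,4-dioxane, 90 °C
Reagents that add atoms: none
Why: Stille coupling (oxidative addition of zerovalent palladium into the vinyl triflate, transfer of the α-oxygenated methyl group in preference to butyl, reductive elimination) should install CH2OAc under neutral conditions that tolerate both free hydroxyl groups.

Step 9
Reactants: 15 [(3R)-2-(hydroxymethyl)-3-[(2S,5E)-1-hydroxy-6,10-dimethylundeca-5,9-dien-2-yl]cyclopent-1-en-1-yl]methyl acetate
Product: 16 [(3R)-2-formyl-3-[(2S,5E)-6,10-dimethyl-1-oxoundeca-5,9-dien-2-yl]cyclopent-1-en-1-yl]methyl acetate (CNP0280859.1)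
Conditions: (COCl)2, DMSO, CH2Cl2, −78 °C; then i-Pr2NEt, −78 °C to −30 °C; cold pH 7 buffer
Reagents that add atoms: none
Why: Swern oxidation activates both hydroxyl groups before base is added, so the allylic and the saturated primary alcohol should be oxidised together to the dialdehyde without lactol formation, acetate cleavage or epimerisation at low temperature.

Compound list
1 | geranyl bromide | BrC/C=C(\C)CCC=C(C)C | starting material
2 | 1,1-dimethoxypropan-2-one | CC(=O)C(OC)OC | starting material
3 | (5E)-1,1-dimethoxy-6,10-dimethylundeca-5,9-dien-2-one | COC(OC)C(=O)CC/C=C(\C)CCC=C(C)C | intermediate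
4 | vinylmagnesium bromide | C=C[Mg]Br | starting material
5 | (6E)-3-(dimethoxymethyl)-7,11-dimethyldodeca-1,6,10-trien-3-ol (racemic) | C=CC(O)(C(OC)OC)CC/C=C(\C)CCC=C(C)C | intermediate
6 | (6E)-1-bromo-3-(dimethoxymethyl)-7,11-dimethyldodeca-2,6,10-triene (2E/2Z mixture) | BrCC=C(C(OC)OC)CC/C=C(\C)CCC=C(C)C | intermediate
7 | methyl acetoacetate | CC(=O)CC(=O)OC | starting material
8 | methyl (10E)-7-(dimethoxymethyl)-11,15-dimethyl-3-oxohexadeca-6,10,14-trienoate (6E/6Z mixture, not isolated) | COC(=O)CC(=O)CCC=C(C(OC)OC)CC/C=C(\C)CCC=C(C)C | intermediate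
9 | methyl (6E,10E)-7-formyl-11,15-dimethyl-3-oxohexadeca-6,10,14-trienoate (not isolated) | COC(=O)CC(=O)CC/C=C(/C=O)CC/C=C(\C)CCC=C(C)C | intermediate
10 | methyl (5R)-5-[(2S,5E)-6,10-dimethyl-1-oxoundeca-5,9-dien-2-yl]-2-oxocyclopentane-1-carboxylate (C1 epimers and enol) | COC(=O)C1C(=O)CC[C@@H]1[C@@H](C=O)CC/C=C(\C)CCC=C(C)C | intermediate
11 | methyl (5R)-5-[(2S,5E)-6,10-dimethyl-1-oxoundeca-5,9-dien-2-yl]-2-{[(trifluoromethyl)sulfonyl]oxy}cyclopent-1-ene-1-carboxylate | COC(=O)C1=C(OS(=O)(=O)C(F)(F)F)CC[C@@H]1[C@@H](C=O)CC/C=C(\C)CCC=C(C)C | intermediate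
12 | (3R)-2-(hydroxymethyl)-3-[(2S,5E)-1-hydroxy-6,10-dimethylundeca-5,9-dien-2-yl]cyclopent-1-en-1-yl trifluoromethanesulfonate | OCC1=C(OS(=O)(=O)C(F)(F)F)CC[C@@H]1[C@@H](CO)CC/C=C(\C)CCC=C(C)C | intermediate
13 | (tributylstannyl)methanol | CCCC[Sn](CCCC)(CCCC)CO | starting material
14 | (tributylstannyl)methyl acetate | CCCC[Sn](CCCC)(CCCC)COC(C)=O | intermediate
15 | [(3R)-2-(hydroxymethyl)-3-[(2S,5E)-1-hydroxy-6,10-dimethylundeca-5,9-dien-2-yl]cyclopent-1-en-1-yl]methyl acetate | CC(=O)OCC1=C(CO)[C@@H]([C@@H](CO)CC/C=C(\C)CCC=C(C)C)CC1 | intermediate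
16 | [(3R)-2-formyl-3-[(2S,5E)-6,10-dimethyl-1-oxoundeca-5,9-dien-2-yl]cyclopent-1-en-1-yl]methyl acetate | CC(=O)OCC1=C(C=O)[C@@H]([C@@H](C=O)CC/C=C(\C)CCC=C(C)C)CC1 | target

Total step count: 9. Longest linear sequence: 8 (steps 1 to 6, 8 and 9).

Steps most likely to fail

Step 4. The cyclisation may suffer from a slow 5-enolendo closure, an acid-mediated racemic background reaction, poor facial selectivity in the enamine protonation, or epimerisation of the α-formyl centre through re-formation of the enamine. The fallback sets out from 8 and returns to the route at 16; it gives up the one-flask annulation and closes the ring last.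
- The alkylation is quenched with aq. NH4Cl and 8 is isolated.
- NaH and Tf2O should give methyl (2Z,10E)-7-(dimethoxymethyl)-11,15-dimethyl-3-{[(trifluoromethyl)sulfonyl]oxy}hexadeca-2,6,10,14-tetraenoate F1.
- i-Bu2AlH at −78 °C should reduce the ester to (2Z,10E)-7-(dimethoxymethyl)-1-hydroxy-11,15-dimethylhexadeca-2,6,10,14-tetraen-3-yl trifluoromethanesulfonate F2.
- Stille coupling with 14 (Pd(PPh3)4, LiCl) should give (2Z,10E)-3-(acetoxymethyl)-7-(dimethoxymethyl)-11,15-dimethylhexadeca-2,6,10,14-tetraen-1-ol F3.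
- MnO2 should oxidise it to (2Z,10E)-3-(acetoxymethyl)-7-(dimethoxymethyl)-11,15-dimethylhexadeca-2,6,10,14-tetraenal F4.
- PPTS in wet acetone should unmask (2Z,6E,10E)-3-(acetoxymethyl)-7-formyl-11,15-dimethylhexadeca-2,6,10,14-tetraenal F5.
- α,α-Diphenylprolinol trimethylsilyl ether with benzoic acid should then convert the acetoxymethyl enal into its dienamine, whose α-carbon adds to the second enal (intramolecular Rauhut–Currier-type Michael addition). Reconjugation gives 16 directly, with both stereocentres set under catalyst control in the final operation; the catalyst enantiomer is chosen for the (3R) ring carbon.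

Step 8. Transmetalation of the sp3 stannane may be slow at the hindered tetrasubstituted vinyl triflate, butyl transfer may compete, and the acetyl group may migrate to the neighbouring allylic hydroxyl. The fallback sets out from 12 and returns at 15; it builds the acetoxymethyl group by carbonylation and reduction on a protected diol.
- TBSCl and imidazole should give (3R)-2-{[tert-butyl(dimethyl)silyl]oxymethyl}-3-[(2S,5E)-1-{[tert-butyl(dimethyl)silyl]oxy}-6,10-dimethylundeca-5,9-dien-2-yl]cyclopent-1-en-1-yl trifluoromethanesulfonate F6.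
- Methoxycarbonylation (Pd(OAc)2, dppp, CO, MeOH, Et3N, DMF) should give methyl (3R)-2-{[tert-butyl(dimethyl)silyl]oxymethyl}-3-[(2S,5E)-1-{[tert-butyl(dimethyl)silyl]oxy}-6,10-dimethylundeca-5,9-dien-2-yl]cyclopent-1-ene-1-carboxylate F7.
- i-Bu2AlH should reduce it to [(3R)-2-{[tert-butyl(dimethyl)silyl]oxymethyl}-3-[(2S,5E)-1-{[tert-butyl(dimethyl)silyl]oxy}-6,10-dimethylundeca-5,9-dien-2-yl]cyclopent-1-en-1-yl]methanol F8.
- Ac2O and pyridine should give [(3R)-2-{[tert-butyl(dimethyl)silyl]oxymethyl}-3-[(2S,5E)-1-{[tert-butyl(dimethyl)silyl]oxy}-6,10-dimethylundeca-5,9-dien-2-yl]cyclopent-1-en-1-yl]methyl acetate F9.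
- HF·pyridine should remove both silyl groups to give 15.

Step 3. Ionisation of the tertiary allylic alcohol may lead to cation–olefin cyclisation onto the chain alkene or to loss of the acetal under the acidic bromination conditions. The fallback sets out from 5 and returns at 8; it replaces the SN2′/SN2 pair by a sigmatropic shift.
- 5 is heated with dimethyl 3-oxopentanedioate (DMAP cat., xylene, 140 °C, methanol distilled off).
- Transesterification should give 3-(dimethoxymethyl)-7,11-dimethyldodeca-1,6,10-trien-3-yl methyl 3-oxopentanedioate F10, which is not isolated.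
- Carroll rearrangement and decarboxylation of F10 should form the same C4–C5 ring bond and give 8.
- 8 is then hydrolysed and cyclised as in the second and third stages of step 4.

Further compounds
F1 | step 4 | methyl (2Z,10E)-7-(dimethoxymethyl)-11,15-dimethyl-3-{[(trifluoromethyl)sulfonyl]oxy}hexadeca-2,6,10,14-tetraenoate | COC(=O)/C=C(\OS(=O)(=O)C(F)(F)F)CCC=C(C(OC)OC)CC/C=C(\C)CCC=C(C)C
F2 | step 4 | (2Z,10E)-7-(dimethoxymethyl)-1-hydroxy-11,15-dimethylhexadeca-2,6,10,14-tetraen-3-yl trifluoromethanesulfonate | OC/C=C(\OS(=O)(=O)C(F)(F)F)CCC=C(C(OC)OC)CC/C=C(\C)CCC=C(C)C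
F3 | step 4 | (2Z,10E)-3-(acetoxymethyl)-7-(dimethoxymethyl)-11,15-dimethylhexadeca-2,6,10,14-tetraen-1-ol | OC/C=C(\COC(C)=O)CCC=C(C(OC)OC)CC/C=C(\C)CCC=C(C)C
F4 | step 4 | (2Z,10E)-3-(acetoxymethyl)-7-(dimethoxymethyl)-11,15-dimethylhexadeca-2,6,10,14-tetraenal | O=C/C=C(\COC(C)=O)CCC=C(C(OC)OC)CC/C=C(\C)CCC=C(C)C
F5 | step 4 | (2Z,6E,10E)-3-(acetoxymethyl)-7-formyl-11,15-dimethylhexadeca-2,6,10,14-tetraenal | O=C/C=C(\COC(C)=O)CC/C=C(/C=O)CC/C=C(\C)CCC=C(C)C
F6 | step 8 | (3R)-2-{[tert-butyl(dimethyl)silyl]oxymethyl}-3-[(2S,5E)-1-{[tert-butyl(dimethyl)silyl]oxy}-6,10-dimethylundeca-5,9-dien-2-yl]cyclopent-1-en-1-yl trifluoromethanesulfonate | CC(C)(C)[Si](C)(C)OCC1=C(OS(=O)(=O)C(F)(F)F)CC[C@@H]1[C@@H](CO[Si](C)(C)C(C)(C)C)CC/C=C(\C)CCC=C(C)C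
F7 | step 8 | methyl (3R)-2-{[tert-butyl(dimethyl)silyl]oxymethyl}-3-[(2S,5E)-1-{[tert-butyl(dimethyl)silyl]oxy}-6,10-dimethylundeca-5,9-dien-2-yl]cyclopent-1-ene-1-carboxylate | COC(=O)C1=C(CO[Si](C)(C)C(C)(C)C)[C@@H]([C@@H](CO[Si](C)(C)C(C)(C)C)CC/C=C(\C)CCC=C(C)C)CC1
F8 | step 8 | [(3R)-2-{[tert-butyl(dimethyl)silyl]oxymethyl}-3-[(2S,5E)-1-{[tert-butyl(dimethyl)silyl]oxy}-6,10-dimethylundeca-5,9-dien-2-yl]cyclopent-1-en-1-yl]methanol | OCC1=C(CO[Si](C)(C)C(C)(C)C)[C@@H]([C@@H](CO[Si](C)(C)C(C)(C)C)CC/C=C(\C)CCC=C(C)C)CC1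
F9 | step 8 | [(3R)-2-{[tert-butyl(dimethyl)silyl]oxymethyl}-3-[(2S,5E)-1-{[tert-butyl(dimethyl)silyl]oxy}-6,10-dimethylundeca-5,9-dien-2-yl]cyclopent-1-en-1-yl]methyl acetate | CC(=O)OCC1=C(CO[Si](C)(C)C(C)(C)C)[C@@H]([C@@H](CO[Si](C)(C)C(C)(C)C)CC/C=C(\C)CCC=C(C)C)CC1
F10 | step 3 | 3-(dimethoxymethyl)-7,11-dimethyldodeca-1,6,10-trien-3-yl methyl 3-oxopentanedioate | COC(=O)CC(=O)CC(=O)OC(C=C)(C(OC)OC)CC/C=C(\C)CCC=C(C)C
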